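**Plan**

1. Numbering (3,7-dioxabicyclo[3.3.0]octane): C1 carries OH, C2 the adjacent aryl, then O3, C4, C5 (ring-fusion CH), C6 (second ArCH), O7, C8; ring A = C1–C5–C6–O7–C8, ring B = C1–C2–O3–C4–C5.
2. Retrosynthesis cuts C1–OH and C2–H (hydroboration of a C1=C2 enol ether), returns C8 to a lactone carbonyl, cuts O3–C4 while re-bonding C4 to C1 (cyclopropane C1–C4–C5), then cuts C1–C4, C1–C5 and O7–C8 back to a β-keto ester and an aryl glycidyl tosylate.
3. Forward: Sharpless epoxide → cyclopropane and ring A (as lactone) in one operation → ring B closed last by strain-release ring expansion → lactone carbonyl taken down to CH2 → hydroboration–oxidation.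
4. Enabling feature: C4 is a CH2 flanked by O3 and the ring-fusion carbon C5, and C1 carries both C2(aryl)–O3 and C8. So C2/O3 can be an aryl ketone and C8 a lactone carbonyl on C1 while C4 is parked as the apex of a cyclopropane C1–C4–C5; this gem-diacyl cyclopropane opens at C4 and recloses through the ketone oxygen.
5. Stereochemistry: absolute sense from the Sharpless epoxidation; C6 is retained from the epoxide and C5 is set by SN2 inversion in the cyclopropanation (aryl at C6 cis to C4, endo); C1 and C2 come from one syn hydroboration on the convex face (1-OH and H-2 exo, aryl at C2 endo).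

Key step: step 4

Remark: the SMILES places both aryl groups endo (each cis to the other ring), i.e. (1R,2R,5S,6S), the isomer that acid would epimerise; strong acid is therefore avoided once a benzylic C–O bond is in place.

Step 1
Reactants: 1 (E)-3-(3,4-dimethoxyphenyl)prop-2-en-1-ol
Product: 2 [(2R,3R)-3-(3,4-dimethoxyphenyl)oxiran-2-yl]methanol
Conditions: Ti(OiPr)4 (10 mol%), D-(−)-diisopropyl tartrate (12 mol%), tBuOOH, 4 Å molecular sieves, CH2Cl2, −20 °C
Reagents that add atoms: tert-butyl hydroperoxide, CC(C)(C)OO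
Why: Katsuki–Sharpless asymmetric epoxidation of an (E)-allylic alcohol, in which D-(−)-tartrate should deliver oxygen to the face that gives the (2R,3R)-epoxide, fixing C6 and (before its later inversion) C5.

Step 2
Reactants: 2 [(2R,3R)-3-(3,4-dimethoxyphenyl)oxiran-2-yl]methanol
Product: 3 [(2R,3R)-3-(3,4-dimethoxyphenyl)oxiran-2-yl]methyl 4-methylbenzenesulfonate
Conditions: TsCl, Et3N, 4-(dimethylamino)pyridine (cat.), CH2Cl2, −10 °C
Reagents that add atoms: 4-toluenesulfonyl chloride, Cc1ccc(cc1)S(Cl)(=O)=O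
Why: Tosylation of the primary alcohol under basic conditions should leave the acid-sensitive aryl epoxide intact and turn C4 into an SN2 electrophile.

Step 3
Reactants: 3 [(2R,3R)-3-(3,4-dimethoxyphenyl)oxiran-2-yl]methyl 4-methylbenzenesulfonate, 4 ethyl 3-(3,4-dimethoxyphenyl)-3-oxopropanoate
Product: 7 (1S,4S,5R)-1-(3,4-dimethoxybenzoyl)-4-(3,4-dimethoxyphenyl)-3-oxabicyclo[3.1.0]hexan-2-one, via epoxy keto ester 5 (not isolated), via cyclopropyl hydroxy ester 6 (not isolated)
Conditions: Cs2CO3 (2.2 equiv), DMF, 0 → 40 °C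
Reagents that add atoms: none
Why: Double alkylation of an active methylene by a glycidyl sulfonate (the malonate/epichlorohydrin cyclopropane-lactone synthesis): the enolate of 4 displaces the tosylate (5), the re-formed enolate opens the epoxide at C5 in a 3-exo-tet SN2 with inversion (6), and the benzylic alkoxide lactonises onto the cis ester, so C6 is retained, C5 is inverted and the aryl ends cis to the cyclopropane CH2, the smaller ester being expected to take the position cis to the carbinol arm.

Step 4
Reactants: 7 (1S,4S,5R)-1-(3,4-dimethoxybenzoyl)-4-(3,4-dimethoxyphenyl)-3-oxabicyclo[3.1.0]hexan-2-one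
Product: 9 (5S,6S)-2,6-bis(3,4-dimethoxyphenyl)-3,7-dioxabicyclo[3.3.0]oct-1-en-8-one (target numbering), via ammonium enolate 8 (not isolated)
Conditions: 1,4-diazabicyclo[2.2.2]octane (DABCO, 20 mol%), DMSO, 90 °C
Reagents that add atoms: none
Why: DABCO should add to the unsubstituted cyclopropane carbon C4 in a homoconjugate SN2 opening, the C1–C4 bond leaving as an enolate stabilised by both the aroyl ketone and the C8 lactone carbonyl (zwitterion 8), and the ketone-enolate oxygen then displaces the ammonium at C4, so that C4 moves from C1 to O3. This is the Cloke–Wilson rearrangement of a gem-diacyl cyclopropane in its amine-catalysed form, the closest known reaction type being the DABCO- or halide-catalysed ring expansion of 1-acylcyclopropane-1-carboxylates to 4,5-dihydrofuran-3-carboxylates. Ring B closes by 5-exo-tet O-alkylation while the cyclopropane is opened in the same event and ring A is untouched. No new stereocentre is formed: C1 becomes sp2, and C5 and C6 are not involved and keep the cis (endo-aryl) relationship set in step 3. The selectivities needed are attack at C4 rather than at the substituted cyclopropane carbon C5, secured by the SN2 preference for the CH2, and closure through the ketone oxygen rather than the lactone carbonyl oxygen, secured because the latter would give a bridged ketene acetal with a bridgehead double bond. The driving force is release of cyclopropane strain together with formation of a push–pull (vinylogous carbonate) enol ether, which also masks the ketone for the lactone reduction that follows.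

Step 5
Reactants: 9 (5S,6S)-2,6-bis(3,4-dimethoxyphenyl)-3,7-dioxabicyclo[3.3.0]oct-1-en-8-one
Product: 10 (5S,6S)-2,6-bis(3,4-dimethoxyphenyl)-3,7-dioxabicyclo[3.3.0]oct-1-en-8-ol (lactol, both C8 epimers)
Conditions: iBu2AlH (1.1 equiv), CH2Cl2, −78 °C; aqueous KNaC4H4O6 work-up
Reagents that add atoms: none
Why: Lactone-to-lactol reduction with iBu2AlH at low temperature: the ketone is already masked as the C1=C2 enol ether, so the C8 carbonyl is the only reducible group and the aluminium hemiacetal should survive to work-up without opening ring A.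

Step 6
Reactants: 10 (5S,6S)-2,6-bis(3,4-dimethoxyphenyl)-3,7-dioxabicyclo[3.3.0]oct-1-en-8-ol
Product: 11 (5S,6S)-2,6-bis(3,4-dimethoxyphenyl)-3,7-dioxabicyclo[3.3.0]oct-1-ene
Conditions: Et3SiH (3 equiv), BF3·OEt2 (20 mol%), CH2Cl2, −78 °C
Reagents that add atoms: none
Why: Silane reduction of a lactol (Kishi-type reductive deoxygenation, here through an allylic dioxa-stabilised cation as in a Ferrier reduction): loss of the C8 hydroxyl gives a cation delocalised over C8–C1–C2 and Et3SiH should deliver hydride to the unsubstituted terminus C8, restoring the aryl-conjugated C1=C2 enol ether and completing removal of the activating carbonyl.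

Step 7
Reactants: 11 (5S,6S)-2,6-bis(3,4-dimethoxyphenyl)-3,7-dioxabicyclo[3.3.0]oct-1-ene
Product: 13 (1R,2R,5S,6S)-2,6-bis(3,4-dimethoxyphenyl)-3,7-dioxabicyclo[3.3.0]octan-1-ol (target), via alkylborane 12 (not isolated)
Conditions: BH3·THF (2.5 equiv), THF, 0 °C → rt; then NaOH (aq), H2O2, 0 °C
Reagents that add atoms: hydrogen peroxide, OO
Why: Brown hydroboration–oxidation of a cyclic enol ether: boron goes to C1 (β to O3 and the non-benzylic carbon) and hydrogen to C2 in a syn addition on the convex face, the face of H-5 and opposite the endo aryl at C6, and oxidation with retention gives the 1-OH cis to H-5 with H-2 exo, so the aryl at C2 is endo as required.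

**Compound list**

1 | (E)-3-(3,4-dimethoxyphenyl)prop-2-en-1-ol | COc1ccc(/C=C/CO)cc1OC | starting material
2 | [(2R,3R)-3-(3,4-dimethoxyphenyl)oxiran-2-yl]methanol | COc1ccc([C@H]2O[C@@H]2CO)cc1OC | intermediate
3 | [(2R,3R)-3-(3,4-dimethoxyphenyl)oxiran-2-yl]methyl 4-methylbenzenesulfonate | COc1ccc([C@H]2O[C@@H]2COS(=O)(=O)c3ccc(C)cc3)cc1OC | intermediate
4 | ethyl 3-(3,4-dimethoxyphenyl)-3-oxopropanoate | CCOC(=O)CC(=O)c1ccc(OC)c(OC)c1 | starting material
5 | ethyl 2-(3,4-dimethoxybenzoyl)-3-[(2R,3R)-3-(3,4-dimethoxyphenyl)oxiran-2-yl]propanoate (epoxy keto ester, both C2 epimers) | COc1ccc([C@H]2O[C@@H]2CC(C(=O)OCC)C(=O)c3ccc(OC)c(OC)c3)cc1OC | intermediate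
6 | ethyl (1S,2R)-1-(3,4-dimethoxybenzoyl)-2-[(S)-(3,4-dimethoxyphenyl)(hydroxy)methyl]cyclopropane-1-carboxylate (cyclopropyl hydroxy ester) | COc1ccc([C@@H](O)[C@@H]2C[C@@]2(C(=O)OCC)C(=O)c3ccc(OC)c(OC)c3)cc1OC | intermediate
7 | (1S,4S,5R)-1-(3,4-dimethoxybenzoyl)-4-(3,4-dimethoxyphenyl)-3-oxabicyclo[3.1.0]hexan-2-one | COc1ccc([C@H]2OC(=O)[C@@]3(C(=O)c4ccc(OC)c(OC)c4)C[C@@H]23)cc1OC | intermediate
8 | 1-{[(2S,3S)-2-(3,4-dimethoxyphenyl)-4-[(3,4-dimethoxyphenyl)(oxido)methylidene]-5-oxooxolan-3-yl]methyl}-4-aza-1-azoniabicyclo[2.2.2]octane (ammonium enolate zwitterion) | COc1ccc([C@H]2OC(=O)C(=C([O-])c3ccc(OC)c(OC)c3)[C@H]2C[N+]45CCN(CC4)CC5)cc1OC | intermediate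
9 | (5S,6S)-2,6-bis(3,4-dimethoxyphenyl)-3,7-dioxabicyclo[3.3.0]oct-1-en-8-one (target numbering) | COc1ccc([C@H]2OC(=O)C3=C(c4ccc(OC)c(OC)c4)OC[C@@H]23)cc1OC | intermediate
10 | (5S,6S)-2,6-bis(3,4-dimethoxyphenyl)-3,7-dioxabicyclo[3.3.0]oct-1-en-8-ol (both C8 epimers) | COc1ccc([C@H]2OC(O)C3=C(c4ccc(OC)c(OC)c4)OC[C@@H]23)cc1OC | intermediate
11 | (5S,6S)-2,6-bis(3,4-dimethoxyphenyl)-3,7-dioxabicyclo[3.3.0]oct-1-ene | COc1ccc([C@H]2OCC3=C(c4ccc(OC)c(OC)c4)OC[C@@H]23)cc1OC | intermediate
12 | [2,6-bis(3,4-dimethoxyphenyl)-3,7-dioxabicyclo[3.3.0]octan-1-yl]borane (boron on the convex face, arrangement as in 13) | COc1ccc([C@H]2OC[C@@]3(B)[C@@H](c4ccc(OC)c(OC)c4)OC[C@@H]23)cc1OC | intermediate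
13 | (1R,2R,5S,6S)-2,6-bis(3,4-dimethoxyphenyl)-3,7-dioxabicyclo[3.3.0]octan-1-ol | COc1ccc([C@H]2OC[C@@]3(O)[C@@H](c4ccc(OC)c(OC)c4)OC[C@@H]23)cc1OC | target

Total step count: 7. Longest linear sequence: 7 steps (1 → 13); compound 4 is bought.

**Steps most likely to fail**

Step 3. The enolate of 4 may be alkylated on oxygen instead of carbon, or may attack the benzylic epoxide carbon. The cyclopropane may also close with the aroyl group instead of the ester cis to the carbinol arm, so that no lactone forms, and liberated ethoxide may cleave the non-enolisable β-keto ester (retro-Claisen). The fallback removes the ketone from the cyclopropanation. It sets out from 3 and comes back at 7. Tosylate 3 is treated with dimethyl malonate and Cs2CO3 in DMF, where the same alkylation, 3-exo-tet opening and lactonisation should give methyl (1S,4S,5R)-4-(3,4-dimethoxyphenyl)-2-oxo-3-oxabicyclo[3.1.0]hexane-1-carboxylate F1 without any cis/trans ambiguity. Hydrolysis with LiOH in THF/H2O and mild acidification, on which the lactone re-closes, should give (1S,4S,5R)-4-(3,4-dimethoxyphenyl)-2-oxo-3-oxabicyclo[3.1.0]hexane-1-carboxylic acid F2. (COCl)2 with catalytic DMF converts it into (1R,4S,5R)-4-(3,4-dimethoxyphenyl)-2-oxo-3-oxabicyclo[3.1.0]hexane-1-carbonyl chloride F3. Negishi acylation of F3 with 3,4-(MeO)2C6H3ZnCl (from 4-bromo-1,2-dimethoxybenzene, Mg, then ZnCl2) and Pd(PPh3)4 in THF should then give 7.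

Step 6. The cationic intermediate may fragment at the C6–O7 bond, with loss of the endo configuration at C6. Adventitious acid may protonate the enol ether, which the silane then reduces, and hydride may be delivered to C2 instead of C8. The fallback avoids cations altogether; it sets out from lactone 9 and comes back at 11. Lawesson's reagent in toluene at 80 °C should give (5S,6S)-2,6-bis(3,4-dimethoxyphenyl)-3,7-dioxabicyclo[3.3.0]oct-1-ene-8-thione F4. Hydride addition with LiBHEt3 in THF at −78 °C and trapping of the thiolate with MeI should give (5S,6S)-2,6-bis(3,4-dimethoxyphenyl)-8-(methylsulfanyl)-3,7-dioxabicyclo[3.3.0]oct-1-ene F5 (both C8 epimers). Radical desulfurisation of F5 with Bu3SnH and azobisisobutyronitrile in toluene at 80 °C should then give 11.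

Step 1. The electron-rich benzylic epoxide may be opened by isopropoxide or tartrate on titanium during the epoxidation or its work-up, and the enantiomeric purity may erode. The fallback uses a base-buffered, metal-free epoxidation; it sets out from 1 and comes back at 2. Silylation of 1 with tBuMe2SiCl and imidazole in DMF gives tert-butyl{[(E)-3-(3,4-dimethoxyphenyl)prop-2-en-1-yl]oxy}dimethylsilane F6. Shi epoxidation follows, with the D-fructose-derived Shi ketone (1,2:4,5-di-O-isopropylidene-β-D-erythro-2,3-hexodiulo-2,6-pyranose), KHSO5 (Oxone) and K2CO3 buffer in MeCN/dimethoxymethane/H2O at 0 °C. It should give tert-butyl{[(2R,3R)-3-(3,4-dimethoxyphenyl)oxiran-2-yl]methoxy}dimethylsilane F7, in the same facial sense as for trans-β-methylstyrene. Desilylation of F7 with Bu4NF in THF gives 2.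

Further compounds
F1 | step 3 | methyl (1S,4S,5R)-4-(3,4-dimethoxyphenyl)-2-oxo-3-oxabicyclo[3.1.0]hexane-1-carboxylate | COc1ccc([C@H]2OC(=O)[C@@]3(C(=O)OC)C[C@@H]23)cc1OC
F2 | step 3 | (1S,4S,5R)-4-(3,4-dimethoxyphenyl)-2-oxo-3-oxabicyclo[3.1.0]hexane-1-carboxylic acid | COc1ccc([C@H]2OC(=O)[C@@]3(C(=O)O)C[C@@H]23)cc1OC
F3 | step 3 | (1R,4S,5R)-4-(3,4-dimethoxyphenyl)-2-oxo-3-oxabicyclo[3.1.0]hexane-1-carbonyl chloride | COc1ccc([C@H]2OC(=O)[C@@]3(C(Cl)=O)C[C@@H]23)cc1OC
F4 | step 6 | (5S,6S)-2,6-bis(3,4-dimethoxyphenyl)-3,7-dioxabicyclo[3.3.0]oct-1-ene-8-thione | COc1ccc([C@H]2OC(=S)C3=C(c4ccc(OC)c(OC)c4)OC[C@@H]23)cc1OC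
F5 | step 6 | (5S,6S)-2,6-bis(3,4-dimethoxyphenyl)-8-(methylsulfanyl)-3,7-dioxabicyclo[3.3.0]oct-1-ene | COc1ccc([C@H]2OC(SC)C3=C(c4ccc(OC)c(OC)c4)OC[C@@H]23)cc1OC
F6 | step 1 | tert-butyl{[(E)-3-(3,4-dimethoxyphenyl)prop-2-en-1-yl]oxy}dimethylsilane | COc1ccc(/C=C/CO[Si](C)(C)C(C)(C)C)cc1OC
F7 | step 1 | tert-butyl{[(2R,3R)-3-(3,4-dimethoxyphenyl)oxiran-2-yl]methoxy}dimethylsilane | COc1ccc([C@H]2O[C@@H]2CO[Si](C)(C)C(C)(C)C)cc1OC
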